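**Retrosynthetic overview**
- 6-Prenylorobol is traced back to its tetrakis(MOM) ether, so all four phenols are freed together in the last operation.
- Ring C is cut at C8a–O1, C4a–C4 and O1–C2. This gives a 3,5-bis(MOM-oxy)-4-prenylbenzyne (ring A) and (E)-2-aryl-3-methoxyacrylic acid (ring B plus C2, C3 and C4).
- The strategy rests on ring A. O1 and the acyl carbon C4 sit on the neighbouring carbons C8a and C4a, O5 flanks C4a, and O5, the C6 prenyl group and O7 mirror each other across the C6···C8a axis. A symmetric 4-prenylphenol therefore leads to only one aryne, and the O5 ether steers O1 to C8a, which places the prenyl group at C6 and not at C8.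
- The aryne precursor comes from phloroglucinol by lithiation and prenylation between two MOM ethers, then carbamate-directed C-silylation and triflation. The acid comes from 3,4-dihydroxyphenylacetic acid by formylation with methyl formate, O-methylation and saponification.
- Ring order: rings A and B are bought as arenes and substituted separately. Ring C is the only ring formed, and it closes in the fragment coupling.

Key step: step 13

Assumption: hydroxymethylene ester 20 is a geometrically labile enol and is drawn without alkene geometry. The E descriptor of 21, 22 and 24 is that of the expected major isomer, and either isomer would close to 25 because the geometry vanishes when methoxide leaves C2.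

Step 1
Reactants: 1 phloroglucinol
Product: 2 3,5-bis(methoxymethoxy)phenol
Conditions: MOMCl (2.1 equiv), i-Pr2NEt (2.5 equiv), DMF, 0 °C → rt; chromatography
Reagents that add atoms: chloromethyl methyl ether (MOMCl), COCCl
Why: Williamson-type MOM etherification of a triphenol whose three hydroxyls are equivalent, so a limited charge of the hard electrophile should give only O-alkylation and a statistical mixture in which the bis-ether is a single compound separable from the mono- and tris-ethers by polarity.

Step 2
Reactants: 2 3,5-bis(methoxymethoxy)phenol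
Product: 3 triisopropyl[3,5-bis(methoxymethoxy)phenoxy]silane
Conditions: TIPSCl, imidazole, DMF, rt
Reagents that add atoms: chlorotriisopropylsilane (TIPSCl), CC(C)[Si](Cl)(C(C)C)C(C)C
Why: Imidazole-promoted silyl ether formation at the only free phenol removes the acidic proton before the lithiation and places a bulky group that shields the two positions next to it.

Step 3
Reactants: 3 triisopropyl[3,5-bis(methoxymethoxy)phenoxy]silane; 4 prenyl bromide (1-bromo-3-methylbut-2-ene)
Product: 7 triisopropyl[3,5-bis(methoxymethoxy)-4-(3-methylbut-2-en-1-yl)phenoxy]silane, via aryllithium 5 (not isolated), via arylcopper 6 (not isolated)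
Conditions: n-BuLi, THF, 0 °C → rt; CuBr·SMe2 (1.1 equiv), −40 °C; 4, −40 °C → rt
Reagents that add atoms: none
Why: Directed ortho-metalation followed by copper-mediated allylic substitution, in which the C–H between the two chelating MOM ethers is the most acidic and the sites beside the TIPS ether are blocked, while the softer arylcopper should displace bromide at the unhindered primary carbon of 4 (SN2 rather than SN2′) and suppress halogen–lithium exchange.

Step 4
Reactants: 7 triisopropyl[3,5-bis(methoxymethoxy)-4-(3-methylbut-2-en-1-yl)phenoxy]silane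
Product: 8 3,5-bis(methoxymethoxy)-4-(3-methylbut-2-en-1-yl)phenol
Conditions: Bu4NF·3H2O, THF, 0 °C
Reagents that add atoms: none
Why: Fluoride-induced cleavage of the phenolic silyl ether, driven by the strong Si–F bond, leaves the MOM acetals and the alkene untouched and gives a phenol with a mirror plane through C1 and C4, so its two ortho positions are equivalent.

Step 5
Reactants: 8 3,5-bis(methoxymethoxy)-4-(3-methylbut-2-en-1-yl)phenol
Product: 9 3,5-bis(methoxymethoxy)-4-(3-methylbut-2-en-1-yl)phenyl N-isopropylcarbamate
Conditions: i-PrNCO, Et3N (cat.), CH2Cl2, rt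
Reagents that add atoms: isopropyl isocyanate, CC(C)N=C=O
Why: Amine-catalysed addition of the phenol to an isocyanate (carbamoylation) installs a strong ortho-directing group whose N–H later allows removal under mild base.

Step 6
Reactants: 9 3,5-bis(methoxymethoxy)-4-(3-methylbut-2-en-1-yl)phenyl N-isopropylcarbamate
Product: 13 3,5-bis(methoxymethoxy)-4-(3-methylbut-2-en-1-yl)-2-(trimethylsilyl)phenyl N-isopropylcarbamate, via N-silyl carbamate 10 (not isolated), via lithiated N-silyl carbamate 11 (not isolated), via C-silylated N-silyl carbamate 12 (not isolated)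
Conditions: TBSOTf (1.1 equiv), TMEDA, Et2O, 0 °C → rt; TMEDA, n-BuLi (2.1 equiv), −78 °C; TMSCl, −78 °C → rt; 10% aq citric acid, rt
Reagents that add atoms: chlorotrimethylsilane (TMSCl), C[Si](C)(C)Cl
Why: Directed ortho-metalation of an O-aryl carbamate, in which transient N-silylation blocks the acidic N–H and the isocyanate elimination it would trigger, the carbamate and the neighbouring MOM ether cooperate to direct n-BuLi to the C–H between them (either of two equivalent sites), TMSCl traps the aryllithium at −78 °C before any anionic ortho-Fries shift, and the N–Si bond is hydrolysed by a work-up too mild to touch the MOM groups.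

Step 7
Reactants: 13 3,5-bis(methoxymethoxy)-4-(3-methylbut-2-en-1-yl)-2-(trimethylsilyl)phenyl N-isopropylcarbamate
Product: 15 3,5-bis(methoxymethoxy)-4-(3-methylbut-2-en-1-yl)-2-(trimethylsilyl)phenyl trifluoromethanesulfonate, via ortho-silylphenol 14 (not isolated)
Conditions: Et2NH, DBU, MeCN, 40 °C; then PhNTf2, MeCN, rt
Reagents that add atoms: N-phenylbis(trifluoromethanesulfonimide) (PhNTf2), O=S(=O)(N(c1ccccc1)S(=O)(=O)C(F)(F)F)C(F)(F)F
Why: E1cB cleavage of the N–H carbamate by DBU expels the phenoxide and isopropyl isocyanate, which diethylamine scavenges as a urea, and O-sulfonylation of the phenoxide with the mild triflyl donor PhNTf2 in the same flask avoids handling the ortho-silylphenol, which is prone to protodesilylation.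

Step 8
Reactants: 16 3,4-dihydroxyphenylacetic acid
Product: 17 methyl 3,4-dihydroxyphenylacetate
Conditions: MeOH, H2SO4 (cat.), reflux
Reagents that add atoms: methanol, CO
Why: Fischer esterification in excess methanol, to which the catechol is inert.

Step 9
Reactants: 17 methyl 3,4-dihydroxyphenylacetate
Product: 18 methyl 3,4-bis(methoxymethoxy)phenylacetate
Conditions: MOMCl, i-Pr2NEt, CH2Cl2, 0 °C → rt, under N2
Reagents that add atoms: chloromethyl methyl ether (MOMCl), COCCl
Why: MOM etherification of both catechol hydroxyls with a hindered amine base too weak to enolise the ester puts the same acid-labile group on both fragments, so one final operation frees all four phenols.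

Step 10
Reactants: 18 methyl 3,4-bis(methoxymethoxy)phenylacetate; 19 methyl formate
Product: 20 methyl 2-[3,4-bis(methoxymethoxy)phenyl]-3-hydroxyacrylate (hydroxymethylene ester, used crude)
Conditions: NaH, 19 (excess), THF, MeOH (cat.), 0 °C → rt; cold 1 M HCl to pH 5
Reagents that add atoms: none
Why: Crossed Claisen condensation of the arylacetate enolate with the non-enolisable formate, pulled to completion by deprotonation of the acidic hydroxymethylene ester, brings in the future C2.

Step 11
Reactants: 20 methyl 2-[3,4-bis(methoxymethoxy)phenyl]-3-hydroxyacrylate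
Product: 21 methyl (E)-2-[3,4-bis(methoxymethoxy)phenyl]-3-methoxyacrylate
Conditions: Me2SO4, K2CO3, DMF, rt
Reagents that add atoms: dimethyl sulfate, COS(=O)(=O)OC
Why: O-alkylation of the ambident formyl-ester enolate with a hard methylating agent in a dipolar aprotic solvent is the standard entry to 2-aryl-3-methoxyacrylates and should favour the E enol ether, with methoxy trans to the ester.

Step 12
Reactants: 21 methyl (E)-2-[3,4-bis(methoxymethoxy)phenyl]-3-methoxyacrylate
Product: 22 (E)-2-[3,4-bis(methoxymethoxy)phenyl]-3-methoxyacrylic acid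
Conditions: LiOH·H2O, THF–MeOH–H2O, 40 °C; cold 1 M HCl to pH 4, EtOAc extraction
Reagents that add atoms: lithium hydroxide, [Li+].[OH-]
Why: Saponification (BAc2) of the methyl ester, with the enol ether and the MOM acetals stable to aqueous base and spared by acidification only to pH 4 in the cold.

Step 13
Reactants: 15 3,5-bis(methoxymethoxy)-4-(3-methylbut-2-en-1-yl)-2-(trimethylsilyl)phenyl trifluoromethanesulfonate; 22 (E)-2-[3,4-bis(methoxymethoxy)phenyl]-3-methoxyacrylic acid
Product: 25 3-[3,4-bis(methoxymethoxy)phenyl]-5,7-bis(methoxymethoxy)-6-(3-methylbut-2-en-1-yl)-4H-chromen-4-one (6-prenylorobol tetrakis(methoxymethyl) ether), via aryne 23 (not isolated), via ortho-hydroxyaryl ketone 24 (not isolated)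
Conditions: 22 (1.0 equiv), 15 (1.3 equiv), dry CsF (4 equiv), THF, sealed tube, 125 °C
Reagents that add atoms: none
Why: Proposed new method: fluoride attacks the SiMe3 group of 15 and triflate leaves to give aryne 23, the carboxylate formed from 22 and CsF adds through oxygen to the aryne carbon remote from the flanking MOM ether (future C8a), and the aryl anion left at C4a attacks the carbonyl of the aryl ester just formed (4-exo-trig), the strained benzoxete alkoxide reopening to the phenoxide of 24 and so setting bonds C8a–O1 and C4a–C4. Phenoxide O1 then closes ring C by 6-endo-trig oxa-Michael addition to the methoxy-bearing carbon C2 and E1cB loss of methoxide, which restores the C2=C3 double bond and makes the closure irreversible. The closest known reaction type is the CsF-promoted formal insertion of arynes into the C–O bond of carboxylic acids in hot THF, which gives ortho-hydroxyaryl ketones and runs on to chromanones with alkenoic acids and to flavones with alkynoic acids, whereas a 3-alkoxy-2-arylacrylic acid as partner and an addition–elimination as the closing event are new. The step needs regioselectivity, oxygen at C8a and acyl at C4a, and this is secured by the C5 MOM ether, whose inductive pull distorts the aryne so that the distal carbon is the more linear and electrophilic one and the developing anion sits beside oxygen, so the prenyl group ends up para to O1 at C6. It also needs acyl transfer to outrun protonation of the aryl anion, which is served by excess dry CsF (the acidic proton is held as CsHF2), the aprotic solvent and the high temperature, with 15 in slight excess because the methanol released can also trap aryne. No stereocentre is formed and the enol ether geometry disappears when methoxide leaves.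

Step 14
Reactants: 25 6-prenylorobol tetrakis(methoxymethyl) ether
Product: 26 6-prenylorobol, 3-(3,4-dihydroxyphenyl)-5,7-dihydroxy-6-(3-methylbut-2-en-1-yl)-4H-chromen-4-one
Conditions: 3 M aq HCl–MeOH (1:9), rt → 40 °C, under Ar; NaHCO3 quench
Reagents that add atoms: none
Why: Acid-catalysed transacetalisation of the four aryl MOM ethers with methanol, a standard final step for prenylated flavonoids, is run dilute and barely warm and stopped at full conversion so that the trisubstituted alkene is not protonated and does not cyclise onto the neighbouring C5 or C7 hydroxyl.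

**Compound list**
1 | phloroglucinol | Oc1cc(O)cc(O)c1 | starting material
2 | 3,5-bis(methoxymethoxy)phenol | COCOc1cc(O)cc(OCOC)c1 | intermediate
3 | triisopropyl[3,5-bis(methoxymethoxy)phenoxy]silane | COCOc1cc(OCOC)cc(O[Si](C(C)C)(C(C)C)C(C)C)c1 | intermediate
4 | prenyl bromide (1-bromo-3-methylbut-2-ene) | CC(C)=CCBr | starting material
5 | 2,6-bis(methoxymethoxy)-4-(triisopropylsilyloxy)phenyllithium (formed in situ) | [Li]c1c(OCOC)cc(O[Si](C(C)C)(C(C)C)C(C)C)cc1OCOC | intermediate
6 | 2,6-bis(methoxymethoxy)-4-(triisopropylsilyloxy)phenylcopper (formed in situ) | [Cu]c1c(OCOC)cc(O[Si](C(C)C)(C(C)C)C(C)C)cc1OCOC | intermediate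
7 | triisopropyl[3,5-bis(methoxymethoxy)-4-(3-methylbut-2-en-1-yl)phenoxy]silane | COCOc1cc(O[Si](C(C)C)(C(C)C)C(C)C)cc(OCOC)c1CC=C(C)C | intermediate
8 | 3,5-bis(methoxymethoxy)-4-(3-methylbut-2-en-1-yl)phenol | COCOc1cc(O)cc(OCOC)c1CC=C(C)C | intermediate
9 | 3,5-bis(methoxymethoxy)-4-(3-methylbut-2-en-1-yl)phenyl N-isopropylcarbamate | CC(C)NC(=O)Oc1cc(OCOC)c(CC=C(C)C)c(OCOC)c1 | intermediate
10 | N-(tert-butyldimethylsilyl) derivative of 9 (formed in situ) | CC(C)N(C(=O)Oc1cc(OCOC)c(CC=C(C)C)c(OCOC)c1)[Si](C)(C)C(C)(C)C | intermediate
11 | 2-lithio derivative of 10 (formed in situ) | CC(C)N(C(=O)Oc1cc(OCOC)c(CC=C(C)C)c(OCOC)c1[Li])[Si](C)(C)C(C)(C)C | intermediate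
12 | 2-(trimethylsilyl) derivative of 10 (formed in situ) | CC(C)N(C(=O)Oc1cc(OCOC)c(CC=C(C)C)c(OCOC)c1[Si](C)(C)C)[Si](C)(C)C(C)(C)C | intermediate
13 | 3,5-bis(methoxymethoxy)-4-(3-methylbut-2-en-1-yl)-2-(trimethylsilyl)phenyl N-isopropylcarbamate | CC(C)NC(=O)Oc1cc(OCOC)c(CC=C(C)C)c(OCOC)c1[Si](C)(C)C | intermediate
14 | 3,5-bis(methoxymethoxy)-4-(3-methylbut-2-en-1-yl)-2-(trimethylsilyl)phenol (formed in situ) | CC(C)=CCc1c(OCOC)cc(O)c([Si](C)(C)C)c1OCOC | intermediate
15 | 3,5-bis(methoxymethoxy)-4-(3-methylbut-2-en-1-yl)-2-(trimethylsilyl)phenyl trifluoromethanesulfonate | CC(C)=CCc1c(OCOC)cc(OS(=O)(=O)C(F)(F)F)c([Si](C)(C)C)c1OCOC | intermediate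
16 | 3,4-dihydroxyphenylacetic acid | OC(=O)Cc1ccc(O)c(O)c1 | starting material
17 | methyl 3,4-dihydroxyphenylacetate | COC(=O)Cc1ccc(O)c(O)c1 | intermediate
18 | methyl 3,4-bis(methoxymethoxy)phenylacetate | COC(=O)Cc1ccc(OCOC)c(OCOC)c1 | intermediate
19 | methyl formate | COC=O | starting material
20 | methyl 2-[3,4-bis(methoxymethoxy)phenyl]-3-hydroxyacrylate (labile enol, geometry undefined) | COC(=O)C(=CO)c1ccc(OCOC)c(OCOC)c1 | intermediate
21 | methyl (E)-2-[3,4-bis(methoxymethoxy)phenyl]-3-methoxyacrylate | CO/C=C(/C(=O)OC)c1ccc(OCOC)c(OCOC)c1 | intermediate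
22 | (E)-2-[3,4-bis(methoxymethoxy)phenyl]-3-methoxyacrylic acid | CO/C=C(/C(=O)O)c1ccc(OCOC)c(OCOC)c1 | intermediate
23 | 3,5-bis(methoxymethoxy)-4-(3-methylbut-2-en-1-yl)benzyne (formed in situ) | COCOC1=C(CC=C(C)C)C(OCOC)=CC#C1 | intermediate
24 | (E)-2-[3,4-bis(methoxymethoxy)phenyl]-1-[6-hydroxy-2,4-bis(methoxymethoxy)-3-(3-methylbut-2-en-1-yl)phenyl]-3-methoxyprop-2-en-1-one (formed in situ) | CO/C=C(/C(=O)c1c(O)cc(OCOC)c(CC=C(C)C)c1OCOC)c1ccc(OCOC)c(OCOC)c1 | intermediate
25 | 6-prenylorobol tetrakis(methoxymethyl) ether | CC(C)=CCc1c(OCOC)cc2occ(-c3ccc(OCOC)c(OCOC)c3)c(=O)c2c1OCOC | intermediate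
26 | 6-prenylorobol | CC(C)=CCc1c(O)cc2occ(-c3ccc(O)c(O)c3)c(=O)c2c1O | target

**Total step count:** 14.
**Longest linear sequence:** 9 steps (steps 1–7, 13 and 14).

**Steps most likely to fail**

1. **Step 13.**
   - What may go wrong: the aryl anion at C4a may be protonated, by CsHF2 or by the methanol released, faster than it attacks the ester carbonyl, which the 3-methoxy group makes electron-rich. The sequence would then halt at O-arylation. Thermal decarboxylation of the acid would be a second drain.
   - Fallback (known chemistry), setting out from 18 and 15 and returning at 25: 18 would be saponified (LiOH·H2O, THF–H2O; cold 1 M HCl to pH 4) to 3,4-bis(methoxymethoxy)phenylacetic acid F1. Its unconjugated, more electrophilic acyl group would be used in the aryne C–O insertion in its established form (15, CsF, THF, 125 °C, through aryne 23). That reaction stops at the deoxybenzoin 2-[3,4-bis(methoxymethoxy)phenyl]-1-[6-hydroxy-2,4-bis(methoxymethoxy)-3-(3-methylbut-2-en-1-yl)phenyl]ethanone F2. C2 would then be added by the classical deoxybenzoin-to-isoflavone condensation with DMF dimethyl acetal (toluene, 90 °C). The resulting enaminone F3 closes onto the free phenol with loss of dimethylamine to give 25.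

2. **Step 6.**
   - What may go wrong: n-BuLi/TMEDA may deprotonate the benzylic-allylic CH2 of the prenyl chain, the silyl triflate may attack a MOM acetal, or the carbamoyl group may shift to carbon on warming. Each would erode the ortho-silylation.
   - Fallback, setting out from 8 and returning at 15, by a halogen-based retro-Brook sequence that needs no carbamate: 8 would be monobrominated with NBS (CH2Cl2, −78 → 0 °C; the para position is blocked and the two ortho sites are equivalent) to 2-bromo-3,5-bis(methoxymethoxy)-4-(3-methylbut-2-en-1-yl)phenol F4. O-Silylation with hexamethyldisilazane (THF, reflux) would give its trimethylsilyl ether F5. Bromine–lithium exchange with n-BuLi (THF, −78 °C) would give the aryllithium F6. A 1,3 O→C silyl shift would convert this into the lithium phenoxide F7 of 14, and trapping with Tf2O at −78 °C would give 15.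

3. **Step 14.**
   - What may go wrong: Brønsted acid may protonate the prenyl alkene before the last MOM group has left. A liberated C5 or C7 hydroxyl could then add to it (chroman formation), or solvent could.
   - Fallback, setting out from 25 and returning at 26, which avoids protic acid: TMSOTf and 2,2′-bipyridyl (CH2Cl2, 0 °C → rt) would exchange each aryl MOM ether for a silyl ether, giving 6-prenylorobol tetrakis(trimethylsilyl) ether F8. The phenolic Si–O bonds would then be hydrolysed simply by adding water at rt to give 26.

**Further compounds**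
F1 | step 13 | 3,4-bis(methoxymethoxy)phenylacetic acid | OC(=O)Cc1ccc(OCOC)c(OCOC)c1
F2 | step 13 | 2-[3,4-bis(methoxymethoxy)phenyl]-1-[6-hydroxy-2,4-bis(methoxymethoxy)-3-(3-methylbut-2-en-1-yl)phenyl]ethanone | CC(C)=CCc1c(OCOC)cc(O)c(C(=O)Cc2ccc(OCOC)c(OCOC)c2)c1OCOC
F3 | step 13 | 2-[3,4-bis(methoxymethoxy)phenyl]-3-(dimethylamino)-1-[6-hydroxy-2,4-bis(methoxymethoxy)-3-(3-methylbut-2-en-1-yl)phenyl]prop-2-en-1-one (enaminone, geometry of no consequence) | CN(C)C=C(C(=O)c1c(O)cc(OCOC)c(CC=C(C)C)c1OCOC)c1ccc(OCOC)c(OCOC)c1
F4 | step 6 | 2-bromo-3,5-bis(methoxymethoxy)-4-(3-methylbut-2-en-1-yl)phenol | CC(C)=CCc1c(OCOC)cc(O)c(Br)c1OCOC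
F5 | step 6 | [2-bromo-3,5-bis(methoxymethoxy)-4-(3-methylbut-2-en-1-yl)phenoxy]trimethylsilane | CC(C)=CCc1c(OCOC)cc(O[Si](C)(C)C)c(Br)c1OCOC
F6 | step 6 | 2,4-bis(methoxymethoxy)-3-(3-methylbut-2-en-1-yl)-6-(trimethylsilyloxy)phenyllithium | CC(C)=CCc1c(OCOC)cc(O[Si](C)(C)C)c([Li])c1OCOC
F7 | step 6 | lithium 3,5-bis(methoxymethoxy)-4-(3-methylbut-2-en-1-yl)-2-(trimethylsilyl)phenoxide | [Li+].CC(C)=CCc1c(OCOC)cc([O-])c([Si](C)(C)C)c1OCOC
F8 | step 14 | 6-prenylorobol tetrakis(trimethylsilyl) ether | CC(C)=CCc1c(O[Si](C)(C)C)cc2occ(-c3ccc(O[Si](C)(C)C)c(O[Si](C)(C)C)c3)c(=O)c2c1O[Si](C)(C)C
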